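(All constants come from no measurement.)

I start from the constants, which read here as the time constants of a loop: free catalyst takes up partner, catalyst intermediate A takes up substrate, and catalyst intermediate B releases product and free catalyst, while partner also decays on its own.

    partner → decomposed reagent (k1 = 0.0043 min⁻¹)
    partner + free catalyst → catalyst intermediate A (k2 = 2.3 M⁻¹ min⁻¹)
    substrate + catalyst intermediate A → catalyst intermediate B (k3 = 1.0 M⁻¹ min⁻¹)
    catalyst intermediate B → free catalyst + product (k4 = 5.7 min⁻¹)

common to all: substrate 1.5 M; partner 1.00 equiv; time 1.0 h
- theta: free catalyst 0.5 mol%
- beta: free catalyst 1 mol%

1. which of these there is most of at the end, counted by the substrate in it, theta (substrate / catalyst intermediate B / product)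
2. which of these there is most of at the end, counted by the substrate in it, beta (substrate / catalyst intermediate B / product)
3. the largest of these amounts at the end, in percent of the substrate charged, theta
4. the largest of these amounts at the end, in percent of the substrate charged, beta

At the charged concentrations, the same in theta and beta, free catalyst lasts 0.290 min on average and catalyst intermediate A 0.667 min. Catalyst intermediate B lasts 0.175 min, the shortest dwell. Their sum is 1.13 min; I call it the cycle time, the sum of the dwell times of the three forms at the concentrations of the moment. Catalyst intermediate A holds the longest dwell, so it is the resting state. The next rung is far higher: the half-life of partner by step 1 is 2.7 h, much longer than a turn. So I take the loop as steady and let [substrate] and [partner] drift slowly beneath it.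

Each turn makes one product per catalyst, so holding the starting cycle time for the whole run gives a ceiling of 26.5% product in theta and 53.0% in beta. The cycle lengthens as [substrate] and [partner] fall, so I expect both flasks to end below these. For theta I commit to substrate, above 73.5%. For beta the ceiling stands over the 47.0% of substrate it leaves, and my reckoning stops without a verdict.

The forecast also reckons with a “steady-state cycle”. It names substrate in theta at 77%, between 75.5% and 78.5%, and substrate in beta at 59%, between 57% and 61%.

The flask gives substrate at 77.2% in theta and substrate at 59.3% in beta, both inside the forecast's ranges. In theta, 57.1% of the partner is still free at the end. With those end amounts, the cycle time has grown to 1.55 min, a factor 1.37 on the start. Catalyst intermediate A's dwell is 55.7% of that, beside 55.8% of the catalyst standing in that form at 1.00 h.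

In a neighbour flask, theta with 0.250 equiv of partner, free catalyst's dwell stretches, and the cycle time starts at 2.00 min. That gives a ceiling of 15.0% product, so substrate above 85.0%. The computed flask ends with 88.9% substrate and 11.1% product.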